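All runs were computed for an exercise; scatter was added.

If a catalyst makes J at a steady rate, a flask behaves like a tank being emptied. Its time constant is the charge of the limiting reagent, the one that runs out first, divided by that rate.

all flasks: G 0.020 M
- dusk: X 0.030 M; Q 4.5 mM; run made earlier
- noon: X 0.030 M; Q 1.5 mM; run made earlier
- teal: X 0.0100 M; Q 3.0 mM; time 30 h
- violet: X 0.0300 M; Q 3.0 mM; time 8.0 h

| run | time / h | J / % |
|---|---|---|
| dusk | 0.250 | 0.8 |
| dusk | 0.417 | 0.7 |
| dusk | 0.833 | 1.2 |
| dusk | 1.33 | 3.5 |
| dusk | 3.00 | 12.7 |
| noon | 0.250 | 0 |
| noon | 0.667 | 0.2 |
| noon | 1.33 | 0.1 |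
| noon | 2.00 | 1.5 |
| noon | 3.00 | 3.9 |

(readings scatter by 1 percentage point)

- which one finishes higher in amount of J, in percent of the G charged ("neither" within 2 percentage points) (teal / violet / neither)
- amount of J at the end, in percent of the G charged, teal
- amount of J at the end, in percent of the G charged, violet

Both runs hold J near zero for about 1 h and then climb. At 3.00 h, dusk reads 3.26 times as high as noon with 3.00 times the Q, so I take the rate as proportional to c_Q. The Q of teal and violet, 3.0 mM, lies midway between the two runs, so I average their late slopes, each taken between its last two readings. That gives 7.91 × 10⁻⁴ M h⁻¹ at c_X = 0.0300 M, a reading that carries the scatter.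

Now carry one quantity: the fill time, limiting charge over rate, 12.6 h for teal if the rate holds. In my reckoning the rate then falls in proportion to what is still to be made, as in a first-order lag, so J is the ceiling times one minus exp(−t/fill time).

In violet G is limiting, so the fill time is 25.3 h and J reaches 27.1%. Two colleagues accept this, but no run varied c_X, and there they part over teal, where X is limiting and, at one X per J, the ceiling is 50.0%.

The first says the rate follows c_X, so with the X of teal at a third of that in the two runs the fill time is 37.9 h, teal reaches 27.3%, and the two flasks tie. The second says c_X sets the ceiling and leaves the rate alone, so the fill time stays 12.6 h, well under the 30 h allowed, and teal reaches 45.4%. I commit to the second's numbers, as a judgement and not a reading.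

The forecast says teal, with teal 30% and violet 26%: “The order in X is untested, which is the main uncertainty”.

The flask gives teal 46.2% and violet 26.0%, so teal finishes higher.

    G + Q → L (k = 1.70 L mol⁻¹ min⁻¹)
    X + L → D (k = 1.30 L mol⁻¹ min⁻¹)
    D → Q + J (k = 0.00660 min⁻¹)
    G + Q → E (k = 0.150 L mol⁻¹ min⁻¹)

At 30.0 h teal keeps 5.24% of its X, with L at 55.6% of the catalyst and D at 7.77%. That tail, where the step X + L runs in proportion to c_X, is the first's region. At 15.0 h the fill time 12.6 h gives 34.8%, and teal holds 31.9%.

Take teal with 0.025 M of X instead. G is now limiting, so the fill time becomes 25.3 h and the reckoning gives 69.5%. The computed flask gives 71.7%.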